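**Retrosynthetic overview**
- Ring C of the flavanone is closed last by cutting O1–C8a and C4–C4a: ring A becomes a 4-aryloxy-3,5-dimethoxybenzyne (C4a≡C8a), and O1–C2–C3–C4 becomes an (S)-β-silyloxy Weinreb amide whose C2 centre is set earlier by asymmetric transfer hydrogenation.
- Enabling feature: in ring A, O1 (on C8a) and the C4 carbonyl (on C4a) are ortho and C5, next to C4a, carries oxygen. This C5–O bond polarises the aryne so that oxygen adds at C8a and the carbanion forms at C4a. The C5/C7 dimethoxy pattern is symmetric about the C6···C8a axis (one aryne only), and the peri C5–O/C4=O pair later allows selective 5-O-demethylation.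
- Aryne precursor: an o-silylaryl triflate from benzyl-protected syringaldehyde (Baeyer–Villiger, bromination, retro-Brook/triflation, hydrogenolysis); the C6–O–aryl ether comes from a Chan–Lam coupling with a pre-built flavone boronic acid.
- Ring order: flavone pyranone ring first (Claisen–Schmidt, iodine/DMSO), flavanone ring C in the key step, then one global BCl3 deprotection.

Key step: step 13

Remark: atom numbers (O1, C2–C8a) are flavanone numbers; the dibenzyl ether of 2,4,6-trihydroxyacetophenone used in step 5 is taken as a catalogue compound (otherwise one O-benzylation from the parent triol).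

**Fragment 1: aryne precursor core**

Step 1
Reactants: 1 4-(benzyloxy)-3,5-dimethoxybenzaldehyde
Product: 3 4-(benzyloxy)-3,5-dimethoxyphenol, via aryl formate 2 (not isolated)
Conditions: mCPBA, CH2Cl2, 0 °C → rt; then K2CO3 (cat.), MeOH, rt
Reagents that add atoms: mCPBA (3-chloroperoxybenzoic acid), O=C(OO)c1cccc(Cl)c1
Why: Baeyer–Villiger (Dakin-type) oxidation of an electron-rich benzaldehyde, in which the trioxygenated aryl group migrates to give formate 2 and catalytic carbonate in methanol transesterifies it to the phenol; no stereocentre is formed.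

Step 2
Reactants: 3 4-(benzyloxy)-3,5-dimethoxyphenol
Product: 4 4-(benzyloxy)-2-bromo-3,5-dimethoxyphenol
Conditions: NBS (1.0 equiv), CH2Cl2, −40 → 0 °C
Reagents that add atoms: N-bromosuccinimide, O=C1CCC(=O)N1Br
Why: Electrophilic aromatic bromination directed by the free phenol; the para position is blocked and the two ortho positions are equivalent by symmetry, so one equivalent of NBS at low temperature should give a single monobromide.

Step 3
Reactants: 4 4-(benzyloxy)-2-bromo-3,5-dimethoxyphenol
Product: 7 4-(benzyloxy)-3,5-dimethoxy-2-(trimethylsilyl)phenyl trifluoromethanesulfonate, via silyl ether 5 (not isolated), via silylphenolate 6 (not isolated)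
Conditions: HMDS, THF, 65 °C, then evaporation; n-BuLi, THF, −100 → −78 °C; Tf2O, −78 → 0 °C
Reagents that add atoms: hexamethyldisilazane, C[Si](C)(C)N[Si](C)(C)C; trifluoromethanesulfonic anhydride, O=S(=O)(OS(=O)(=O)C(F)(F)F)C(F)(F)F
Why: Standard conversion of an o-bromophenol into an o-silylaryl triflate by O-silylation, bromine–lithium exchange, anionic 1,3-O-to-C silyl migration (retro-Brook rearrangement) to phenolate 6 and O-triflation, all tolerated by aryl methyl and benzyl ethers at −78 °C or below.

Step 4
Reactants: 7 4-(benzyloxy)-3,5-dimethoxy-2-(trimethylsilyl)phenyl trifluoromethanesulfonate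
Product: 8 4-hydroxy-3,5-dimethoxy-2-(trimethylsilyl)phenyl trifluoromethanesulfonate
Conditions: H2 (1 atm), Pd/C, EtOAc, rt
Reagents that add atoms: none
Why: Catalytic hydrogenolysis of the benzyl aryl ether under neutral conditions, which should leave the aryl triflate and the aryl–silicon bond untouched.

**Fragment 2: flavone boronic acid**

Step 5
Reactants: 9 1-[2,4-bis(benzyloxy)-6-hydroxyphenyl]ethan-1-one; 10 4-bromobenzaldehyde
Product: 11 (2E)-1-[2,4-bis(benzyloxy)-6-hydroxyphenyl]-3-(4-bromophenyl)prop-2-en-1-one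
Conditions: KOH, EtOH/THF, rt
Reagents that add atoms: none
Why: Claisen–Schmidt (crossed aldol) condensation of the acetophenone enolate with a non-enolisable aldehyde, followed by E1cB dehydration to the thermodynamically favoured E-enone while the chelated 2'-hydroxyl stays free.

Step 6
Reactants: 11 (2E)-1-[2,4-bis(benzyloxy)-6-hydroxyphenyl]-3-(4-bromophenyl)prop-2-en-1-one
Product: 12 5,7-bis(benzyloxy)-2-(4-bromophenyl)-4H-chromen-4-one
Conditions: I2 (10 mol %), DMSO, 130 °C
Reagents that add atoms: none
Why: Iodine-catalysed oxidative cyclisation of a 2'-hydroxychalcone (oxa-Michael closure, α-iodination and elimination, with DMSO reoxidising the hydrogen iodide), a standard flavone synthesis that benzyl ethers and the aryl bromide should survive.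

Step 7
Reactants: 12 5,7-bis(benzyloxy)-2-(4-bromophenyl)-4H-chromen-4-one
Product: 13 5,7-bis(benzyloxy)-2-[4-(4,4,5,5-tetramethyl-1,3,2-dioxaborolan-2-yl)phenyl]-4H-chromen-4-one
Conditions: B2pin2, Pd(dppf)Cl2 (3 mol %), KOAc, 1,4-dioxane, 90 °C
Reagents that add atoms: bis(pinacolato)diboron, CC1(C)OB(B2OC(C)(C)C(C)(C)O2)OC1(C)C
Why: Miyaura borylation of an aryl bromide that is activated for oxidative addition by the para pyranone, with a base (KOAc) too weak to harm the flavone.

Step 8
Reactants: 13 5,7-bis(benzyloxy)-2-[4-(4,4,5,5-tetramethyl-1,3,2-dioxaborolan-2-yl)phenyl]-4H-chromen-4-one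
Product: 14 {4-[5,7-bis(benzyloxy)-4-oxo-4H-chromen-2-yl]phenyl}boronic acid
Conditions: NaIO4, NH4OAc, acetone/H2O, rt
Reagents that add atoms: water, O
Why: Oxidative cleavage of the pinacol ester, in which periodate destroys the pinacol released in the hydrolysis equilibrium and so drives the boronate to the free boronic acid needed for the copper coupling.

**Union of fragments 1 and 2**

Step 9
Reactants: 8 4-hydroxy-3,5-dimethoxy-2-(trimethylsilyl)phenyl trifluoromethanesulfonate; 14 {4-[5,7-bis(benzyloxy)-4-oxo-4H-chromen-2-yl]phenyl}boronic acid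
Product: 15 4-{4-[5,7-bis(benzyloxy)-4-oxo-4H-chromen-2-yl]phenoxy}-3,5-dimethoxy-2-(trimethylsilyl)phenyl trifluoromethanesulfonate
Conditions: Cu(OAc)2, pyridine, 4 Å molecular sieves, CH2Cl2, dry air, rt
Reagents that add atoms: none
Why: Chan–Lam O-arylation (transmetalation of the boronic acid to the copper phenolate and reductive elimination from trivalent copper) at room temperature with only pyridine as base, conditions that should neither cleave the triflate nor trigger the silyl group and that accept electron-rich 2,6-disubstituted phenols.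

**Fragment 3: chiral amide**

Step 10
Reactants: 16 N-methoxy-N-methylacetamide; 17 4-(benzyloxy)benzoyl chloride
Product: 19 3-[4-(benzyloxy)phenyl]-N-methoxy-N-methyl-3-oxopropanamide, via amide enolate 18 (not isolated)
Conditions: LDA (2.2 equiv), THF, −78 °C; then 17, −78 → 0 °C; aq. NH4Cl
Reagents that add atoms: none
Why: Crossed Claisen condensation (C-acylation) of the lithium amide enolate 18 with an aroyl chloride, in which the second equivalent of enolate deprotonates the more acidic β-keto amide as it forms and so prevents double acylation.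

Step 11
Reactants: 19 3-[4-(benzyloxy)phenyl]-N-methoxy-N-methyl-3-oxopropanamide
Product: 20 (3S)-3-[4-(benzyloxy)phenyl]-3-hydroxy-N-methoxy-N-methylpropanamide
Conditions: RuCl(p-cymene)[(S,S)-TsDPEN] (1 mol %), HCO2H/Et3N (5:2), EtOAc, 30 °C
Reagents that add atoms: none
Why: Noyori–Ikariya asymmetric transfer hydrogenation of an aryl ketone, in which hydride and proton are delivered in the six-membered outer-sphere transition state to the carbonyl face fixed by the CH/π contact between the cymene ligand and the aryl ring, so that the (S,S)-ligand should set the new carbinol centre as S, as for acetophenone-type substrates.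

Step 12
Reactants: 20 (3S)-3-[4-(benzyloxy)phenyl]-3-hydroxy-N-methoxy-N-methylpropanamide
Product: 21 (3S)-3-[4-(benzyloxy)phenyl]-N-methoxy-N-methyl-3-[(trimethylsilyl)oxy]propanamide
Conditions: TMSCl, imidazole, CH2Cl2, 0 °C (used without chromatography)
Reagents that add atoms: chlorotrimethylsilane, C[Si](C)(C)Cl
Why: Routine O-silylation of a secondary alcohol with imidazole as base and nucleophilic catalyst, which does not touch the stereocentre and masks the only acidic proton of the nucleophile.

**Key step and deprotection**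

Step 13
Reactants: 15 4-{4-[5,7-bis(benzyloxy)-4-oxo-4H-chromen-2-yl]phenoxy}-3,5-dimethoxy-2-(trimethylsilyl)phenyl trifluoromethanesulfonate; 21 (3S)-3-[4-(benzyloxy)phenyl]-N-methoxy-N-methyl-3-[(trimethylsilyl)oxy]propanamide
Product: 26 (2S)-2-[4-(benzyloxy)phenyl]-6-{4-[5,7-bis(benzyloxy)-4-oxo-4H-chromen-2-yl]phenoxy}-5,7-dimethoxy-2,3-dihydro-4H-chromen-4-one, via alkoxide 22 (not isolated), via aryne 23 (not isolated), via aryl anion 24 (not isolated), via aminal alkoxide 25 (not isolated)
Conditions: CsF, 18-crown-6, THF, 0 °C → rt, slow addition of 15; then AcOH/NaOAc buffer (pH 5), 0 °C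
Reagents that add atoms: none
Why: Proposed new method: fluoride removes both silyl groups, giving alkoxide 22 from 21 and, by loss of triflate from 15, aryne 23; 22 adds through oxygen to C8a, and the resulting aryl anion 24 at C4a attacks the Weinreb carbonyl to give the tetrahedral aminal alkoxide 25, which collapses to the C4 ketone only in the buffered quench. The closest known reactions are the aryne annulation of methyl salicylates to xanthones (O-arylation followed by intramolecular acyl substitution) and the insertion of arynes into the C–O bond of carboxylic acids; new is the use of an aliphatic β-alkoxide that carries a stereocentre and of an amide as the acyl donor. Ring C is closed by intermolecular C8a–O1 bond formation followed by a 6-exo-trig attack of C4a on the amide carbonyl, a formal [4+2] annulation across the aryne. No lasting stereocentre is created: C2 is carried in from 21 with none of its bonds made or broken, the transient C4 centre of 25 vanishes on collapse, and because no proton source is present and the ketone stays masked as 25 while base is around, C3 cannot be enolised, so the retro-oxa-Michael opening that would scramble C2 is shut off. The step needs attack of oxygen at C8a and not at C4a, which is secured by the C5 methoxy group next to C4a, whose inductive pull distorts the aryne so that nucleophiles add at the remote carbon and the carbanion develops beside the oxygen-bearing carbon, while the symmetric substitution of 15 excludes any second aryne. It also needs ring closure to beat protonation of 24, which the silyl-masked, proton-free nucleophile and the six-membered transition state should provide.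

Step 14
Reactants: 26 (2S)-2-[4-(benzyloxy)phenyl]-6-{4-[5,7-bis(benzyloxy)-4-oxo-4H-chromen-2-yl]phenoxy}-5,7-dimethoxy-2,3-dihydro-4H-chromen-4-one
Product: 27 (2S)-6-[4-(5,7-dihydroxy-4-oxo-4H-chromen-2-yl)phenoxy]-5-hydroxy-2-(4-hydroxyphenyl)-7-methoxy-2,3-dihydro-4H-chromen-4-one
Conditions: BCl3, C6HMe5, CH2Cl2, −78 → 0 °C; then MeOH, 0 °C
Reagents that add atoms: none
Why: Lewis-acid ether cleavage in which BCl3, with pentamethylbenzene as a non-basic benzyl cation scavenger, removes the three benzyl ethers at −78 °C and on warming cleaves the C5 methyl ether selectively through the six-membered boron chelate with the peri C4 carbonyl, while the unchelated C7 methyl ether, the diaryl ether and the configuration at C2 (no bond to C2 is involved) should be preserved.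

**Compound list**

1 | 4-(benzyloxy)-3,5-dimethoxybenzaldehyde | COc1cc(C=O)cc(OC)c1OCc1ccccc1 | starting material
2 | 4-(benzyloxy)-3,5-dimethoxyphenyl formate (formed in the flask) | COc1cc(OC=O)cc(OC)c1OCc1ccccc1 | intermediate
3 | 4-(benzyloxy)-3,5-dimethoxyphenol | COc1cc(O)cc(OC)c1OCc1ccccc1 | intermediate
4 | 4-(benzyloxy)-2-bromo-3,5-dimethoxyphenol | COc1cc(O)c(Br)c(OC)c1OCc1ccccc1 | intermediate
5 | [4-(benzyloxy)-2-bromo-3,5-dimethoxyphenoxy]trimethylsilane (formed in the flask) | COc1cc(O[Si](C)(C)C)c(Br)c(OC)c1OCc1ccccc1 | intermediate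
6 | lithium 4-(benzyloxy)-3,5-dimethoxy-2-(trimethylsilyl)phenolate (formed in the flask) | COc1cc([O-])c([Si](C)(C)C)c(OC)c1OCc1ccccc1.[Li+] | intermediate
7 | 4-(benzyloxy)-3,5-dimethoxy-2-(trimethylsilyl)phenyl trifluoromethanesulfonate | COc1cc(OS(=O)(=O)C(F)(F)F)c([Si](C)(C)C)c(OC)c1OCc1ccccc1 | intermediate
8 | 4-hydroxy-3,5-dimethoxy-2-(trimethylsilyl)phenyl trifluoromethanesulfonate | COc1cc(OS(=O)(=O)C(F)(F)F)c([Si](C)(C)C)c(OC)c1O | intermediate
9 | 1-[2,4-bis(benzyloxy)-6-hydroxyphenyl]ethan-1-one | CC(=O)c1c(O)cc(OCc2ccccc2)cc1OCc1ccccc1 | starting material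
10 | 4-bromobenzaldehyde | O=Cc1ccc(Br)cc1 | starting material
11 | (2E)-1-[2,4-bis(benzyloxy)-6-hydroxyphenyl]-3-(4-bromophenyl)prop-2-en-1-one | O=C(/C=C/c1ccc(Br)cc1)c1c(O)cc(OCc2ccccc2)cc1OCc1ccccc1 | intermediate
12 | 5,7-bis(benzyloxy)-2-(4-bromophenyl)-4H-chromen-4-one | Brc1ccc(-c2cc(=O)c3c(OCc4ccccc4)cc(OCc4ccccc4)cc3o2)cc1 | intermediate
13 | 5,7-bis(benzyloxy)-2-[4-(4,4,5,5-tetramethyl-1,3,2-dioxaborolan-2-yl)phenyl]-4H-chromen-4-one | CC1(C)OB(c2ccc(-c3cc(=O)c4c(OCc5ccccc5)cc(OCc5ccccc5)cc4o3)cc2)OC1(C)C | intermediate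
14 | {4-[5,7-bis(benzyloxy)-4-oxo-4H-chromen-2-yl]phenyl}boronic acid | OB(O)c1ccc(-c2cc(=O)c3c(OCc4ccccc4)cc(OCc4ccccc4)cc3o2)cc1 | intermediate
15 | 4-{4-[5,7-bis(benzyloxy)-4-oxo-4H-chromen-2-yl]phenoxy}-3,5-dimethoxy-2-(trimethylsilyl)phenyl trifluoromethanesulfonate | COc1cc(OS(=O)(=O)C(F)(F)F)c([Si](C)(C)C)c(OC)c1Oc1ccc(-c2cc(=O)c3c(OCc4ccccc4)cc(OCc4ccccc4)cc3o2)cc1 | intermediate
16 | N-methoxy-N-methylacetamide | CC(=O)N(C)OC | starting material
17 | 4-(benzyloxy)benzoyl chloride | O=C(Cl)c1ccc(OCc2ccccc2)cc1 | starting material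
18 | lithium 1-[methoxy(methyl)amino]ethen-1-olate (formed in the flask) | [Li+].C=C([O-])N(C)OC | intermediate
19 | 3-[4-(benzyloxy)phenyl]-N-methoxy-N-methyl-3-oxopropanamide | CON(C)C(=O)CC(=O)c1ccc(OCc2ccccc2)cc1 | intermediate
20 | (3S)-3-[4-(benzyloxy)phenyl]-3-hydroxy-N-methoxy-N-methylpropanamide | CON(C)C(=O)C[C@H](O)c1ccc(OCc2ccccc2)cc1 | intermediate
21 | (3S)-3-[4-(benzyloxy)phenyl]-N-methoxy-N-methyl-3-[(trimethylsilyl)oxy]propanamide | CON(C)C(=O)C[C@H](O[Si](C)(C)C)c1ccc(OCc2ccccc2)cc1 | intermediate
22 | cesium (1S)-1-[4-(benzyloxy)phenyl]-3-[methoxy(methyl)amino]-3-oxopropan-1-olate (formed in the flask) | CON(C)C(=O)C[C@H]([O-])c1ccc(OCc2ccccc2)cc1.[Cs+] | intermediate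
23 | 5,7-bis(benzyloxy)-2-[4-(3,4-didehydro-2,6-dimethoxyphenoxy)phenyl]-4H-chromen-4-one, the C4a≡C8a aryne (formed in the flask) | COC1=C(Oc2ccc(-c3cc(=O)c4c(OCc5ccccc5)cc(OCc5ccccc5)cc4o3)cc2)C(OC)=CC#C1 | intermediate
24 | cesium salt of the C4a carbanion of (3S)-3-[4-(benzyloxy)phenyl]-3-(4-{4-[5,7-bis(benzyloxy)-4-oxo-4H-chromen-2-yl]phenoxy}-3,5-dimethoxyphenoxy)-N-methoxy-N-methylpropanamide, carbanion at ring position 2 between the new ether carbon and the methoxy carbon (formed in the flask) | COC1=CC(O[C@@H](CC(=O)N(C)OC)c2ccc(OCc3ccccc3)cc2)=[C-]C(OC)=C1Oc1ccc(-c2cc(=O)c3c(OCc4ccccc4)cc(OCc4ccccc4)cc3o2)cc1.[Cs+] | intermediate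
25 | cesium (2S)-2-[4-(benzyloxy)phenyl]-6-{4-[5,7-bis(benzyloxy)-4-oxo-4H-chromen-2-yl]phenoxy}-5,7-dimethoxy-4-[methoxy(methyl)amino]-3,4-dihydro-2H-chromen-4-olate, both C4 epimers (formed in the flask) | COc1cc2c(c(OC)c1Oc1ccc(-c3cc(=O)c4c(OCc5ccccc5)cc(OCc5ccccc5)cc4o3)cc1)C([O-])(N(C)OC)C[C@@H](c1ccc(OCc3ccccc3)cc1)O2.[Cs+] | intermediate
26 | (2S)-2-[4-(benzyloxy)phenyl]-6-{4-[5,7-bis(benzyloxy)-4-oxo-4H-chromen-2-yl]phenoxy}-5,7-dimethoxy-2,3-dihydro-4H-chromen-4-one | COc1cc2c(c(OC)c1Oc1ccc(-c3cc(=O)c4c(OCc5ccccc5)cc(OCc5ccccc5)cc4o3)cc1)C(=O)C[C@@H](c1ccc(OCc3ccccc3)cc1)O2 | intermediate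
27 | (2S)-6-[4-(5,7-dihydroxy-4-oxo-4H-chromen-2-yl)phenoxy]-5-hydroxy-2-(4-hydroxyphenyl)-7-methoxy-2,3-dihydro-4H-chromen-4-one | COc1cc2c(c(O)c1Oc1ccc(-c3cc(=O)c4c(O)cc(O)cc4o3)cc1)C(=O)C[C@@H](c1ccc(O)cc1)O2 | target

**Step count and risks**

Total step count: 14. Longest linear sequence: 7 steps (steps 1–4, 9, 13, 14; the sequence through steps 5–8 is equally long).

Steps most likely to fail:

1. Step 13 (proposed new method). What may go wrong: protonation of the aryl anion before ring closure; a 1,5-proton shift from C3 followed by β-elimination of the aryloxide; or early collapse of the tetrahedral intermediate, with base-induced ring opening and loss of configuration at C2. Fallback, from 15 back to 26, by the known insertion of arynes into the C–O bond of carboxylic acids: heating 15 with commercial (2E)-3-[4-(benzyloxy)phenyl]prop-2-enoic acid and CsF in THF (sealed tube, 125 °C) should give, through carboxylate addition at C8a and acyl transfer to C4a, the 2'-hydroxychalcone F1. Under the same conditions, or with NaOAc in EtOH at reflux, this should close by oxa-Michael addition to the racemic flavanone F2. Preparative HPLC on a chiral stationary phase then delivers the (2S)-enantiomer 26. This variant forms O1–C2 last and gives up the carried-in stereocentre.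

2. Step 9. What may go wrong: slow copper-mediated C–O bond formation at the doubly ortho-substituted phenol, so that protodeboronation and oxidative homocoupling of the boronic acid take over, or erosion of the silyl triflate on long exposure. Fallback, from 14 (with 8) back to 15, by metal-free arylation with a diaryliodonium salt: 4-iodoanisole is oxidised with mCPBA and BF3·OEt2 in CH2Cl2 and treated with 14 to give the aryl(4-methoxyphenyl)iodonium tetrafluoroborate F3. The potassium phenolate of 8 (t-BuOK, 1.0 equiv, THF, 0 °C) should then take over the electron-poorer flavonylphenyl group at rt and give 15.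

3. Step 14. What may go wrong: ionisation of the benzylic C2–O1 bond under the Lewis acid (ring opening, capture by the scavenger or loss of configuration at C2), or incomplete cleavage of the C5 methyl ether. Fallback, from 26 back to 27, in two separate mild operations: hydrogenolysis (H2, Pd/C, THF/EtOAc, rt) removes the three benzyl ethers and gives the 5-O-methyl ether F4. Chelation-controlled demethylation with MgI2 etherate (THF, 50 °C) then frees only the peri C5 hydroxyl to give 27.

Further compounds
F1 | step 13 | (2E)-3-[4-(benzyloxy)phenyl]-1-(3-{4-[5,7-bis(benzyloxy)-4-oxo-4H-chromen-2-yl]phenoxy}-6-hydroxy-2,4-dimethoxyphenyl)prop-2-en-1-one | COc1cc(O)c(C(=O)/C=C/c2ccc(OCc3ccccc3)cc2)c(OC)c1Oc1ccc(-c2cc(=O)c3c(OCc4ccccc4)cc(OCc4ccccc4)cc3o2)cc1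
F2 | step 13 | racemic 2-[4-(benzyloxy)phenyl]-6-{4-[5,7-bis(benzyloxy)-4-oxo-4H-chromen-2-yl]phenoxy}-5,7-dimethoxy-2,3-dihydro-4H-chromen-4-one | COc1cc2c(c(OC)c1Oc1ccc(-c3cc(=O)c4c(OCc5ccccc5)cc(OCc5ccccc5)cc4o3)cc1)C(=O)CC(c1ccc(OCc3ccccc3)cc1)O2
F3 | step 9 | {4-[5,7-bis(benzyloxy)-4-oxo-4H-chromen-2-yl]phenyl}(4-methoxyphenyl)iodonium tetrafluoroborate | COc1ccc([I+]c2ccc(-c3cc(=O)c4c(OCc5ccccc5)cc(OCc5ccccc5)cc4o3)cc2)cc1.F[B-](F)(F)F
F4 | step 14 | (2S)-6-[4-(5,7-dihydroxy-4-oxo-4H-chromen-2-yl)phenoxy]-2-(4-hydroxyphenyl)-5,7-dimethoxy-2,3-dihydro-4H-chromen-4-one | COc1cc2c(c(OC)c1Oc1ccc(-c3cc(=O)c4c(O)cc(O)cc4o3)cc1)C(=O)C[C@@H](c1ccc(O)cc1)O2
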